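The route cuts ring A (C1–C5, C10; labdane numbering) at C3–C4. Ring B is built first as a cyclohexene. It carries C5–CH(CH3)CO2Me as both C4 epimers and a quaternary C10 (methyl plus a 3-tosyloxypropyl arm trans to the C5 substituent). Its C8 ketone is masked as a silyl enol ether. One deprotonation flattens C4, and the ester enolate closes ring A by 6-exo-tet alkylation. The epimer mixture converges on one quaternary C4 with equatorial CO2Me and axial methyl. The step exploits the enolisable C18 ester on C4 beside the C5–H ring-fusion methine. Allylic 1,3-strain and the tether from C10 leave only one enolate face open.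

Key step: step 7

Remark: labdane numbering is used for all compounds. Ring A is C1–C5 plus C10, ring B is C5–C10, and the side chain is C11–C16. C17 is the exocyclic methylene carbon, C18 the ester carbon, C19 the methyl on C4, and C20 the methyl on C10. The target is read as an ent-labdane with 4S,5S,9R,10S,13R configuration.

Step 1
Reactants: 1 2-methylcyclohex-2-en-1-one
Product: 2 (R)-2-methylcyclohex-2-en-1-ol
Conditions: (S)-Me-CBS oxazaborolidine [(S)-1-methyl-3,3-diphenyltetrahydro-1H,3H-pyrrolo[1,2-c][1,3,2]oxazaborole] (cat.), BH3·SMe2, THF, −20 °C; then MeOH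
Reagents that add atoms: none
Why: In this Corey–Bakshi–Shibata reduction the oxazaborolidine binds the ketone with the larger 2-methylvinyl flank turned away and delivers hydride to one face only, so the carbinol carbon (future C9) should form as the R alcohol without hydroboration of the trisubstituted alkene.

Step 2
Reactants: 2 (R)-2-methylcyclohex-2-en-1-ol; 3 trimethyl orthopropionate
Product: 5 methyl 2-[(1R)-2-methylcyclohex-2-en-1-yl]propanoate (both C4 epimers), via ketene acetal 4 (not isolated)
Conditions: EtCO2H (cat.), neat 3, 140 °C, MeOH distilled off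
Reagents that add atoms: trimethyl orthopropionate CCC(OC)(OC)OC
Why: In this Johnson orthoester Claisen rearrangement the suprafacial [3,3] shift of 4 carries the C9–O configuration to the new C5–C4 bond (C5 R) and moves the alkene to C9=C10, while the uncontrolled C4 centre does not matter because step 7 erases it.

Step 3
Reactants: 5 methyl 2-[(1R)-2-methylcyclohex-2-en-1-yl]propanoate
Product: 6 methyl 2-[(1R)-2-methyl-4-oxocyclohex-2-en-1-yl]propanoate (both C4 epimers)
Conditions: CrO3, 3,5-dimethylpyrazole, CH2Cl2, −20 °C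
Reagents that add atoms: chromium trioxide O=[Cr](=O)=O
Why: This chromium-mediated allylic oxidation attacks the only ring methylene allylic to the trisubstituted alkene (C8) and gives the conjugated C8 enone under nearly neutral conditions that should leave C5 untouched.

Step 4
Reactants: 6 methyl 2-[(1R)-2-methyl-4-oxocyclohex-2-en-1-yl]propanoate; 7 allyltributylstannane
Product: 8 methyl 2-[(1R,2R)-4-(tert-butyldimethylsilyloxy)-2-methyl-2-(prop-2-enyl)cyclohex-3-en-1-yl]propanoate
Conditions: TBSOTf, CH2Cl2, −78 °C; Et3N quench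
Reagents that add atoms: allyltributylstannane C=CC[Sn](CCCC)(CCCC)CCCC; tert-butyldimethylsilyl trifluoromethanesulfonate CC(C)(C)[Si](C)(C)OS(=O)(=O)C(F)(F)F
Why: In this silyl-triflate-promoted Hosomi–Sakurai-type conjugate allylation the 3-silyloxyallyl cation is attacked at C10 anti to the C5 substituent (held pseudoaxial by allylic 1,2-strain with the C10 methyl), so the quaternary centre is set trans and the C8 oxygen is trapped regiospecifically as the C8=C9 silyl enol ether.

Step 5
Reactants: 8 methyl 2-[(1R,2R)-4-(tert-butyldimethylsilyloxy)-2-methyl-2-(prop-2-enyl)cyclohex-3-en-1-yl]propanoate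
Product: 10 methyl 2-[(1R,2R)-4-(tert-butyldimethylsilyloxy)-2-(3-hydroxypropyl)-2-methylcyclohex-3-en-1-yl]propanoate, via alkylborane 9 (not isolated)
Conditions: 9-BBN, THF, 0 °C to rt; then H2O2, aq. NaOH, 0 °C
Reagents that add atoms: hydrogen peroxide OO
Why: In this Brown hydroboration–oxidation 9-BBN adds anti-Markovnikov to the monosubstituted allyl alkene far faster than to the hindered trisubstituted silyl enol ether, and cold alkaline peroxide then gives the primary C3 alcohol with no change at any stereocentre.

Step 6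
Reactants: 10 methyl 2-[(1R,2R)-4-(tert-butyldimethylsilyloxy)-2-(3-hydroxypropyl)-2-methylcyclohex-3-en-1-yl]propanoate
Product: 11 methyl 2-[(1R,2R)-4-(tert-butyldimethylsilyloxy)-2-methyl-2-(3-tosyloxypropyl)cyclohex-3-en-1-yl]propanoate
Conditions: TsCl, Et3N, DMAP (cat.), CH2Cl2, 0 °C
Reagents that add atoms: 4-toluenesulfonyl chloride Cc1ccc(cc1)S(=O)(=O)Cl
Why: This standard sulfonylation of a primary alcohol turns C3 into an SN2 electrophile under mildly basic conditions that leave the silyl enol ether and the ester alone.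

Step 7
Reactants: 11 methyl 2-[(1R,2R)-4-(tert-butyldimethylsilyloxy)-2-methyl-2-(3-tosyloxypropyl)cyclohex-3-en-1-yl]propanoate
Product: 13 methyl (1S,4aR,8aS)-6-(tert-butyldimethylsilyloxy)-1,4a-dimethyl-1,2,3,4,4a,7,8,8a-octahydronaphthalene-1-carboxylate, via lithium enolate 12 (not isolated)
Conditions: LiN(iPr)2, THF–DMPU, −78 °C to rt
Reagents that add atoms: none
Why: LiN(iPr)2 removes C4–H from either epimer of 11 to give the same planar ester enolate 12, which displaces the primary tosylate at C3 in an intramolecular SN2 reaction. The closest known reaction type is the intramolecular alkylation of an ester enolate used to make cyclohexanecarboxylates with a quaternary alpha carbon. Ring A closes in the favoured 6-(enolexo)-exo-tet mode and can only become trans-fused because C1 on C10 and C4 on C5 were set trans in step 4. The only new stereocentre is C4: allylic 1,3-strain makes the enolate C4=C18 bond eclipse C5–H, the C4 methyl then lies between C6 and C10, and the C1–C3 tether reaches only the enolate face turned toward C10, so CO2Me should end equatorial and the methyl axial, syn to C20. The step needs chemoselective enolisation, secured by masking the C8 ketone as a base-stable silyl enol ether, and it needs C-alkylation to beat O-alkylation and elimination, secured by the six-membered transition state, the primary sulfonate and DMPU. Because C4 is planar in 12, the epimer composition of 11 is irrelevant and the mixture converges on one product.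

Step 8
Reactants: 13 methyl (1S,4aR,8aS)-6-(tert-butyldimethylsilyloxy)-1,4a-dimethyl-1,2,3,4,4a,7,8,8a-octahydronaphthalene-1-carboxylate; 14 Eschenmoser's salt
Product: 17 methyl (1S,4aR,8aS)-1,4a-dimethyl-5-methylidene-6-oxodecahydronaphthalene-1-carboxylate, via Mannich base 15 (not isolated), via ammonium iodide 16 (not isolated)
Conditions: 14, CH2Cl2, rt, aq. NaHCO3 wash; MeI, Et2O; DBU, CH2Cl2, rt
Reagents that add atoms: N,N-dimethylmethyleneiminium iodide C[N+](C)=C.[I-]
Why: A Mannich reaction of the silyl enol ether followed by Hofmann-type elimination of the quaternised amine installs C11 regiospecifically at C9 because the enol ether fixed in step 4 is the only nucleophilic carbon, and the transient C9 centre of 15 disappears again in the exocyclic enone.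

Step 9
Reactants: 17 methyl (1S,4aR,8aS)-1,4a-dimethyl-5-methylidene-6-oxodecahydronaphthalene-1-carboxylate; 18 2-[(trimethylsilyl)methyl]allyl acetate
Product: 20 methyl (1S,4aR,5S,8aS)-5-[3-(acetoxymethyl)but-3-enyl]-1,4a-dimethyl-6-oxodecahydronaphthalene-1-carboxylate, via titanium enolate 19 (not isolated)
Conditions: TiCl4, CH2Cl2, −78 °C; then H2O
Reagents that add atoms: 2-[(trimethylsilyl)methyl]allyl acetate CC(=O)OCC(=C)C[Si](C)(C)C
Why: In this Hosomi–Sakurai conjugate addition the TiCl4-activated exocyclic enone is attacked at its unhindered C11 terminus by the allylsilane (loss of the silyl group regenerates a 1,1-disubstituted alkene), and axial protonation of 19 from the face opposite the axial C20 methyl should place the side chain equatorial at C9.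

Step 10
Reactants: 20 methyl (1S,4aR,5S,8aS)-5-[3-(acetoxymethyl)but-3-enyl]-1,4a-dimethyl-6-oxodecahydronaphthalene-1-carboxylate
Product: 21 methyl (1S,4aR,5S,8aS)-5-[3-(hydroxymethyl)but-3-enyl]-1,4a-dimethyl-6-oxodecahydronaphthalene-1-carboxylate
Conditions: K2CO3 (cat.), MeOH, rt
Reagents that add atoms: none
Why: Base-catalysed transesterification frees the allylic alcohol and at the same time equilibrates the enolisable C9 centre of the rigid trans-decalone toward the more stable equatorial side-chain epimer, while the hindered C18 methyl ester can only exchange methoxide degenerately.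

Step 11
Reactants: 21 methyl (1S,4aR,5S,8aS)-5-[3-(hydroxymethyl)but-3-enyl]-1,4a-dimethyl-6-oxodecahydronaphthalene-1-carboxylate; 22 methyltriphenylphosphonium bromide
Product: 23 methyl (1S,4aS,5R,8aS)-5-[3-(hydroxymethyl)but-3-enyl]-1,4a-dimethyl-6-methylidenedecahydronaphthalene-1-carboxylate
Conditions: 22, KOtBu (excess), THF, 0 °C to reflux
Reagents that add atoms: methyltriphenylphosphonium bromide C[P+](c1ccccc1)(c1ccccc1)c1ccccc1.[Br-]
Why: Wittig methylenation with excess ylide (one equivalent is consumed by the free alcohol) converts the C8 ketone into the C8=C17 exocyclic alkene, the quaternary-flanked C18 ester is too hindered to react, and any enolisation can only return C9 to its favoured equatorial epimer.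

Step 12
Reactants: 23 methyl (1S,4aS,5R,8aS)-5-[3-(hydroxymethyl)but-3-enyl]-1,4a-dimethyl-6-methylidenedecahydronaphthalene-1-carboxylate
Product: 24 methyl (1S,4aS,5R,8aS)-5-{2-[(2S)-2-(hydroxymethyl)oxiran-2-yl]ethyl}-1,4a-dimethyl-6-methylidenedecahydronaphthalene-1-carboxylate
Conditions: Ti(OiPr)4 (cat.), L-(+)-diisopropyl tartrate (cat.), t-BuOOH, 4 Å molecular sieves, CH2Cl2, −20 °C
Reagents that add atoms: tert-butyl hydroperoxide CC(C)(C)OO
Why: The Sharpless asymmetric epoxidation is directed by the allylic hydroxyl so that only C13=C14 reacts (C8=C17 has no directing group), and the L-(+)-tartrate catalyst delivers oxygen to the face that gives the 13S epoxide, as is the rule for 2-substituted allylic alcohols.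

Step 13
Reactants: 24 methyl (1S,4aS,5R,8aS)-5-{2-[(2S)-2-(hydroxymethyl)oxiran-2-yl]ethyl}-1,4a-dimethyl-6-methylidenedecahydronaphthalene-1-carboxylate; 25 trimethylsulfonium iodide
Product: 27 methyl (1S,4aS,5R,8aS)-5-[(3R)-3-hydroxy-3-(hydroxymethyl)pent-4-en-1-yl]-1,4a-dimethyl-6-methylidenedecahydronaphthalene-1-carboxylate, via sulfonium betaine 26 (not isolated)
Conditions: 25, n-BuLi (excess), THF, −10 °C to rt
Reagents that add atoms: trimethylsulfonium iodide C[S+](C)C.[I-]
Why: In this one-carbon homologation of a terminal epoxide to an allylic alcohol the excess dimethylsulfonium methylide opens the epoxide at its CH2 terminus and 26 loses dimethyl sulfide by elimination, so the C13–O bond is never broken, a possible Payne shift is degenerate, and the configuration is retained (the descriptor changes from S to R only through the priority rules).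

Compound list
1 | 2-methylcyclohex-2-en-1-one | CC1=CCCCC1=O | starting material
2 | (R)-2-methylcyclohex-2-en-1-ol | O[C@@H]1CCCC=C1C | intermediate
3 | trimethyl orthopropionate | CCC(OC)(OC)OC | starting material
4 | mixed ketene acetal, 1-methoxyprop-1-enyl (R)-2-methylcyclohex-2-enyl ether | CC=C(OC)O[C@@H]1CCCC=C1C | intermediate
5 | methyl 2-[(1R)-2-methylcyclohex-2-en-1-yl]propanoate (both C4 epimers) | C1CC[C@H](C(C)C(=O)OC)C(C)=C1 | intermediate
6 | methyl 2-[(1R)-2-methyl-4-oxocyclohex-2-en-1-yl]propanoate (both C4 epimers) | O=C1CC[C@H](C(C)C(=O)OC)C(C)=C1 | intermediate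
7 | allyltributylstannane | C=CC[Sn](CCCC)(CCCC)CCCC | starting material
8 | methyl 2-[(1R,2R)-4-(tert-butyldimethylsilyloxy)-2-methyl-2-(prop-2-enyl)cyclohex-3-en-1-yl]propanoate | C1=C(O[Si](C)(C)C(C)(C)C)CC[C@H](C(C)C(=O)OC)[C@@]1(C)CC=C | intermediate
9 | B-alkyl-9-borabicyclo[3.3.1]nonane formed from 8 (boron on C3) | C1=C(O[Si](C)(C)C(C)(C)C)CC[C@H](C(C)C(=O)OC)[C@@]1(C)CCCB1C2CCCC1CCC2 | intermediate
10 | methyl 2-[(1R,2R)-4-(tert-butyldimethylsilyloxy)-2-(3-hydroxypropyl)-2-methylcyclohex-3-en-1-yl]propanoate | C1=C(O[Si](C)(C)C(C)(C)C)CC[C@H](C(C)C(=O)OC)[C@@]1(C)CCCO | intermediate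
11 | methyl 2-[(1R,2R)-4-(tert-butyldimethylsilyloxy)-2-methyl-2-(3-tosyloxypropyl)cyclohex-3-en-1-yl]propanoate | C1=C(O[Si](C)(C)C(C)(C)C)CC[C@H](C(C)C(=O)OC)[C@@]1(C)CCCOS(=O)(=O)c1ccc(C)cc1 | intermediate
12 | lithium ester enolate of 11 (C4 planar) | C1=C(O[Si](C)(C)C(C)(C)C)CC[C@H](C(C)=C([O-])OC)[C@@]1(C)CCCOS(=O)(=O)c1ccc(C)cc1.[Li+] | intermediate
13 | methyl (1S,4aR,8aS)-6-(tert-butyldimethylsilyloxy)-1,4a-dimethyl-1,2,3,4,4a,7,8,8a-octahydronaphthalene-1-carboxylate | C1=C(O[Si](C)(C)C(C)(C)C)CC[C@H]2[C@@]1(C)CCC[C@]2(C)C(=O)OC | intermediate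
14 | Eschenmoser's salt (N,N-dimethylmethyleneiminium iodide) | C[N+](C)=C.[I-] | starting material
15 | Mannich base, 9-(dimethylaminomethyl) 8-ketone (C9 unassigned) | CN(C)CC1C(=O)CC[C@H]2[C@@]1(C)CCC[C@]2(C)C(=O)OC | intermediate
16 | trimethylammonium iodide of 15 | C[N+](C)(C)CC1C(=O)CC[C@H]2[C@@]1(C)CCC[C@]2(C)C(=O)OC.[I-] | intermediate
17 | methyl (1S,4aR,8aS)-1,4a-dimethyl-5-methylidene-6-oxodecahydronaphthalene-1-carboxylate | C=C1C(=O)CC[C@H]2[C@@]1(C)CCC[C@]2(C)C(=O)OC | intermediate
18 | 2-[(trimethylsilyl)methyl]allyl acetate | CC(=O)OCC(=C)C[Si](C)(C)C | starting material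
19 | trichlorotitanium C8=C9 enolate carrying the full C11–C14/C16 chain | CC(=O)OCC(=C)CCC1=C(O[Ti](Cl)(Cl)Cl)CC[C@H]2[C@@]1(C)CCC[C@]2(C)C(=O)OC | intermediate
20 | methyl (1S,4aR,5S,8aS)-5-[3-(acetoxymethyl)but-3-enyl]-1,4a-dimethyl-6-oxodecahydronaphthalene-1-carboxylate | CC(=O)OCC(=C)CC[C@@H]1C(=O)CC[C@H]2[C@@]1(C)CCC[C@]2(C)C(=O)OC | intermediate
21 | methyl (1S,4aR,5S,8aS)-5-[3-(hydroxymethyl)but-3-enyl]-1,4a-dimethyl-6-oxodecahydronaphthalene-1-carboxylate | C=C(CO)CC[C@@H]1C(=O)CC[C@H]2[C@@]1(C)CCC[C@]2(C)C(=O)OC | intermediate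
22 | methyltriphenylphosphonium bromide | C[P+](c1ccccc1)(c1ccccc1)c1ccccc1.[Br-] | starting material
23 | methyl (1S,4aS,5R,8aS)-5-[3-(hydroxymethyl)but-3-enyl]-1,4a-dimethyl-6-methylidenedecahydronaphthalene-1-carboxylate | C=C(CO)CC[C@@H]1C(=C)CC[C@H]2[C@@]1(C)CCC[C@]2(C)C(=O)OC | intermediate
24 | methyl (1S,4aS,5R,8aS)-5-{2-[(2S)-2-(hydroxymethyl)oxiran-2-yl]ethyl}-1,4a-dimethyl-6-methylidenedecahydronaphthalene-1-carboxylate | C1[C@@](O1)(CO)CC[C@@H]2C(=C)CC[C@H]3[C@@]2(C)CCC[C@]3(C)C(=O)OC | intermediate
25 | trimethylsulfonium iodide | C[S+](C)C.[I-] | starting material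
26 | sulfonium bis-alkoxide betaine (dimethylsulfonio group on C15, lithium salt) | C[S+](C)CC[C@@]([O-])(C[O-])CC[C@@H]1C(=C)CC[C@H]2[C@@]1(C)CCC[C@]2(C)C(=O)OC.[Li+] | intermediate
27 | methyl (1S,4aS,5R,8aS)-5-[(3R)-3-hydroxy-3-(hydroxymethyl)pent-4-en-1-yl]-1,4a-dimethyl-6-methylidenedecahydronaphthalene-1-carboxylate | C=C[C@@](O)(CO)CC[C@@H]1C(=C)CC[C@H]2[C@@]1(C)CCC[C@]2(C)C(=O)OC | target

Total step count: 13. Longest linear sequence: 13.

Steps most likely to fail

Step 4. The stannane may attack the carbonyl carbon instead of the hindered C10. Alternatively, the activated enone may lose its gamma proton, which would erode the C5 configuration. The fallback sets out from 6 and replaces the Lewis-acid/stannane addition by an organocopper conjugate addition. Allylcopper made from allylmagnesium bromide, CuBr·SMe2 and LiCl, in the presence of Me3SiCl, should give the trimethylsilyl enol ether F1. KOtBu at low temperature cleaves its silyl group to the regiodefined potassium enolate F2. Silylation of F2 on oxygen with TBSCl brings the material back to the route at 8.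

Step 7. Deprotonation of the hindered C4–H may be sluggish, so that base-induced elimination of the sulfonate competes, or the facial bias at the enolate may be incomplete. The fallback sets out from 10 and closes ring A by carbonyl addition instead of substitution.
- No leaving group is present in 10, so it can be doubly deprotonated with LiN(iPr)2 at higher temperature. Quenching with 1,2-dibromotetrachloroethane gives the tertiary bromo ester F3.
- Dess–Martin periodinane oxidises the primary alcohol to the bromo aldehyde F4.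
- SmI2 effects an intramolecular Reformatsky reaction to the 3-hydroxy ester F5, under the same 1,3-strain bias at C4.
- 1,1'-Thiocarbonyldiimidazole gives the imidazolyl thiocarbonate F6.
- Barton–McCombie deoxygenation (Bu3SnH, AIBN) returns to the route at 13.

Step 9. TiCl4 may ionise the allylic acetate of the silane, or the exocyclic enone may oligomerise before the C11–C12 bond forms. The fallback sets out from 17 and builds the chain at the ketone oxidation level.
- Commercial 1-(tert-butyldimethylsilyloxy)propan-2-one is converted with LiN(iPr)2 and Me3SiCl into the kinetic silyl enol ether F7.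
- A Mukaiyama–Michael addition of F7 to 17 (BF3·OEt2), followed by brief DBU equilibration of C9, gives the 8,13-diketone F8.
- Non-basic Takai–Lombardo methylenation (Zn, CH2Br2, TiCl4) of both ketones gives the bis-methylidene silyl ether F9.
- Bu4NF returns to the route at 23.

Further compounds
F1 | step 4 | trimethylsilyl enol ether analogue of 8 | C1=C(O[Si](C)(C)C)CC[C@H](C(C)C(=O)OC)[C@@]1(C)CC=C
F2 | step 4 | potassium C8=C9 enolate | C1=C([O-])CC[C@H](C(C)C(=O)OC)[C@@]1(C)CC=C.[K+]
F3 | step 7 | tertiary bromo ester with free C3 alcohol | C1=C(O[Si](C)(C)C(C)(C)C)CC[C@H](C(C)(Br)C(=O)OC)[C@@]1(C)CCCO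
F4 | step 7 | bromo aldehyde (C3 aldehyde) | C1=C(O[Si](C)(C)C(C)(C)C)CC[C@H](C(C)(Br)C(=O)OC)[C@@]1(C)CCC=O
F5 | step 7 | 3-hydroxy ester with ring A closed (C3 unassigned) | C1=C(O[Si](C)(C)C(C)(C)C)CC[C@H]2[C@@]1(C)CCC(O)[C@]2(C)C(=O)OC
F6 | step 7 | imidazolyl thiocarbonate of F5 | C1=C(O[Si](C)(C)C(C)(C)C)CC[C@H]2[C@@]1(C)CCC(OC(=S)n1ccnc1)[C@]2(C)C(=O)OC
F7 | step 9 | 3-(tert-butyldimethylsilyloxy)-2-(trimethylsilyloxy)prop-1-ene | C=C(O[Si](C)(C)C)CO[Si](C)(C)C(C)(C)C
F8 | step 9 | 8,13-diketone with C16 silyl ether | CC(C)(C)[Si](C)(C)OCC(=O)CC[C@@H]1C(=O)CC[C@H]2[C@@]1(C)CCC[C@]2(C)C(=O)OC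
F9 | step 9 | bis-methylidene silyl ether (tert-butyldimethylsilyl ether of 23) | C=C(CO[Si](C)(C)C(C)(C)C)CC[C@@H]1C(=C)CC[C@H]2[C@@]1(C)CCC[C@]2(C)C(=O)OC
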